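**Retrosynthetic overview**

1. Sarcodictyin A is taken back to its C4 methyl ketal and C8 alcohol (late acylation with N-methylurocanic acid), and that to the bridged 2-methoxy-2,5-dihydrofuran 21.
2. The dihydrofuran ring (O, C7, C6, C5, C4) is made by gold-catalysed enlargement of a C6–C7 oxirane onto the neighbouring C4≡C5 alkyne inside the ten-membered ring. What makes this possible: the ring oxygen sits on fully substituted C7, 1,4 to C4 across the cis C5=C6 bond; C4 is at the ketone level and can be stored as an alkyne carbon; C7 carries no hydrogen, so the enlargement cannot run on to a furan.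
3. The ten-membered carbocycle is closed at C5–C6 by a CrCl2/NiCl2 alkynyl iodide–aldehyde reaction; the oxirane then comes from the resulting 6,7-diol.
4. C7 and C8 come from a (Z)-allylic alcohol by Sharpless epoxidation and titanium-assisted benzoate opening; C2=C3(CO2Me)–C4≡C5 comes from a bromo-Wittig olefination and Sonogashira coupling.
5. The cyclohexene with C1, C10 and C14 comes from (R)-α-phellandrene by dichloroketene [2+2] addition and cleavage of the cyclobutanone. Ring order: cyclohexene (given), temporary cyclobutanone, ten-membered carbocycle, oxirane, dihydrofuran.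

Key step: step 19

Remark on numbering: sarcodictyin positions are used throughout. The ten-membered ring is C1–C10, the cyclohexene is C1, C10–C14, the ester carbon C15 sits on C3, and the oxygen bridge runs C4–O–C7.

Remark on C6: the C6 carbinol of 18, 19 and 20 is carried as both epimers, because C6 becomes an sp2 carbon in step 19.

Remark on the tartrate: the choice of L-(+)-diethyl tartrate in step 8 was derived from the known outcome with (E)-primary allylic alcohols, which give (2S,3S)-epoxy alcohols.

**Route**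

Step 1
Reactants: 1 (R)-(−)-α-phellandrene
Product: 2 cis-fused 8,8-dichloro-2-methyl-5-(propan-2-yl)bicyclo[4.2.0]oct-2-en-7-one (C=O on C1, CCl2 on C10)
Conditions: Cl3CCOCl, Zn (activated), Et2O, ultrasound, 15–20 °C
Reagents that add atoms: trichloroacetyl chloride ClC(=O)C(Cl)(Cl)Cl (source of dichloroketene O=C=C(Cl)Cl)
Why: Thermal ketene–alkene [2+2] cycloaddition with dichloroketene made in the flask; the ketene carbonyl carbon should bond to the diene terminus C1, only the disubstituted alkene should react, and addition anti to the isopropyl group sets C1 and C10 cis to each other and trans to C14.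

Step 2
Reactants: 2 dichlorocyclobutanone
Product: 3 cis-fused 2-methyl-5-(propan-2-yl)bicyclo[4.2.0]oct-2-en-7-one
Conditions: Zn, AcOH, 70 °C
Reagents that add atoms: none
Why: Zinc-mediated reductive dechlorination of an α,α-dichloroketone, which touches no stereocentre.

Step 3
Reactants: 3 cyclobutanone
Product: 4 (E)-8-[(dimethylamino)methylidene]-2-methyl-5-(propan-2-yl)bicyclo[4.2.0]oct-2-en-7-one
Conditions: t-BuOCH(NMe2)2 (neat), 60 °C
Reagents that add atoms: tert-butoxybis(dimethylamino)methane CN(C)C(OC(C)(C)C)N(C)C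
Why: Aminomethylenation with Bredereck's reagent at the only enolisable methylene (C9), giving the vinylogous amide.

Step 4
Reactants: 4 enaminone
Product: 5 methyl 2-(2,2-dimethoxyethyl)-3-methyl-6-(propan-2-yl)cyclohex-3-ene-1-carboxylate (C1/C10 cis, C14 trans)
Conditions: p-TsOH·H2O (1.2 equiv), MeOH, reflux; then NaHCO3
Reagents that add atoms: methanol CO
Why: Acid-mediated methanolysis of the α-aminomethylene cyclobutanone is a strain-driven retro-Claisen cleavage of C2–C9 that leaves C2 as the methyl ester on C1 and, after methanolysis of the enamine, C8 as the dimethyl acetal, without touching C1 or C10.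

Step 5
Reactants: 5 ester acetal
Product: 6 methyl 3-methyl-2-(2-oxoethyl)-6-(propan-2-yl)cyclohex-3-ene-1-carboxylate (C8 aldehyde)
Conditions: 1 M HCl, THF, 0 °C → rt
Reagents that add atoms: water O
Why: Mild acetal hydrolysis, which the ester, the trisubstituted alkene and the ring stereocentres should survive.

Step 6
Reactants: 6 C8 aldehyde
Product: 7 (Z)-enoate diester (C8=C7(CH3)–C6O2Me, C9 cis to C6)
Conditions: (CF3CH2O)2P(O)CH(CH3)CO2Me, KN(SiMe3)2, 18-crown-6, THF, −78 °C
Reagents that add atoms: methyl 2-[bis(2,2,2-trifluoroethoxy)phosphoryl]propanoate COC(=O)C(C)P(=O)(OCC(F)(F)F)OCC(F)(F)F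
Why: Still–Gennari variant of the Horner–Wadsworth–Emmons olefination, which should give the (Z)-trisubstituted enoate under kinetic control.

Step 7
Reactants: 7 (Z)-enoate diester
Product: 8 (Z)-allylic alcohol diol (C2–OH and C6–OH)
Conditions: i-Bu2AlH (5 equiv), CH2Cl2, −78 → 0 °C; aq. KNaC4H4O6
Reagents that add atoms: none
Why: Hydride reduction of both esters to primary alcohols by i-Bu2AlH, which leaves the alkenes and the Z geometry intact.

Step 8
Reactants: 8 (Z)-allylic alcohol diol
Product: 9 (7S,8R)-7,8-epoxy diol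
Conditions: Ti(OiPr)4 (20 mol %), L-(+)-diethyl tartrate (24 mol %), t-BuOOH, 4 Å MS, CH2Cl2, −20 °C
Reagents that add atoms: tert-butyl hydroperoxide CC(C)(C)OO
Why: Sharpless asymmetric epoxidation is hydroxyl-directed and so should leave C11=C12 alone; the tartrate chooses the alkene face (reagent control) and fixes the C7–O bond that is kept to the end.

Step 9
Reactants: 9 epoxy diol
Product: 10 C8 benzoate triol (7S,8S; free C2–OH, C6–OH, C7–OH)
Conditions: Ti(OiPr)4 (1.5 equiv), PhCO2H (1.5 equiv), CH2Cl2, rt
Reagents that add atoms: benzoic acid OC(=O)c1ccccc1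
Why: Titanium-assisted opening of a 2,3-epoxy alcohol by a carboxylic acid at the carbon remote from the hydroxymethyl group (here secondary C8, next to fully substituted C7) with SN2 inversion, which should give the target configuration at C8 and keep C7.

Step 10
Reactants: 10 C8 benzoate triol
Product: 11 C6/C7 acetonide with free C2–OH
Conditions: Me2C(OMe)2, PPTS (cat.), acetone, rt
Reagents that add atoms: 2,2-dimethoxypropane COC(C)(C)OC
Why: Acetonide formation selects the 1,2-diol and leaves the isolated C2 primary alcohol free.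

Step 11
Reactants: 11 acetonide alcohol
Product: 12 C2 aldehyde
Conditions: Dess–Martin periodinane, NaHCO3, CH2Cl2, 0 °C → rt
Reagents that add atoms: none
Why: Dess–Martin oxidation under buffered, non-basic conditions should give the aldehyde without epimerising C1.

Step 12
Reactants: 12 C2 aldehyde
Product: 13 methyl (Z)-α-bromoacrylate (C2=C3(Br)CO2Me, Br cis to C1)
Conditions: Ph3P=CHCO2Me, NBS, CH2Cl2, −20 °C; then 12, rt → 40 °C
Reagents that add atoms: methyl (triphenylphosphoranylidene)acetate COC(=O)C=P(c1ccccc1)(c1ccccc1)c1ccccc1; N-bromosuccinimide O=C1CCC(=O)N1Br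
Why: Wittig olefination with the stabilised bromo ylide made in the flask should place the ester trans to C1, so the bromine sits cis to C1 as the ring needs.

Step 13
Reactants: 13 α-bromoacrylate
Product: 14 trimethylsilyl enyne ester (C3–C4≡C5–SiMe3)
Conditions: HC≡CSiMe3, Pd(PPh3)2Cl2 (5 mol %), CuI (10 mol %), Et3N, THF, rt
Reagents that add atoms: ethynyltrimethylsilane C#C[Si](C)(C)C
Why: Sonogashira coupling of the vinyl bromide with retention of alkene geometry installs C4≡C5 cis to C1.

Step 14
Reactants: 14 trimethylsilyl enyne ester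
Product: 15 iodoalkyne (C5–I)
Conditions: NIS, AgNO3 (10 mol %), acetone, rt, dark
Reagents that add atoms: N-iodosuccinimide O=C1CCC(=O)N1I
Why: Silver-catalysed iododesilylation of the alkynylsilane under neutral conditions, which should spare the isolated alkene and the electron-poor enyne.

Step 15
Reactants: 15 iodoalkyne acetonide
Product: 16 iodoalkyne 6,7-diol
Conditions: AcOH/THF/H2O (3:1:1), 40 °C
Reagents that add atoms: none
Why: Mild acid hydrolysis of the acetonide, which the benzoate, the iodoalkyne and the esters should tolerate.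

Step 16
Reactants: 16 iodoalkyne 6,7-diol
Product: 17 iodoalkyne α-hydroxy aldehyde (C6 aldehyde, free C7–OH)
Conditions: SO3·pyridine, DMSO, i-Pr2NEt, CH2Cl2, 0 °C
Reagents that add atoms: none
Why: Parikh–Doering oxidation takes the primary C6 alcohol to the aldehyde; the tertiary C7–OH cannot be oxidised and activated DMSO does not cleave the glycol.

Step 17
Reactants: 17 iodoalkyne α-hydroxy aldehyde
Product: 18 macrocyclic enyne 6,7-diol (ten-membered ring, both C6 epimers)
Conditions: CrCl2 (6 equiv), NiCl2 (2 mol %), THF, rt, 2 mM, slow addition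
Reagents that add atoms: none
Why: Nozaki–Hiyama–Kishi reaction of an alkynyl iodide with an aldehyde: divalent chromium inserts into the C–I bond and the alkynylchromium adds to the aldehyde in the presence of esters and a free hydroxyl, a ring closure of the kind known for nine- and ten-membered cycloalkynes; C6 is not controlled and need not be.

Step 18
Reactants: 18 macrocyclic enyne 6,7-diol
Product: 20 macrocyclic alkynyl oxirane (C6–C7 oxirane next to C4≡C5), via C6 mesylate 19 (not isolated)
Conditions: MsCl, Et3N, CH2Cl2, −30 °C; then DBU, rt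
Reagents that add atoms: none
Why: Selective sulfonylation of the secondary propargylic C6–OH, then intramolecular Williamson (3-exo-tet) displacement by the tertiary C7 oxygen; the C7–O bond is not broken, so C7 keeps its configuration.

Step 19
Reactants: 20 macrocyclic alkynyl oxirane
Product: 21 bridged 4-methoxy-4,7-epoxy (2,5-dihydrofuran) ketal with C8 benzoate
Conditions: Ph3PAuNTf2 (5 mol %), MeOH (3 equiv), 4 Å MS, CH2Cl2, 0 °C → rt
Reagents that add atoms: methanol CO
Why: Proposed new method: monovalent gold π-activates C4≡C5; the oxirane oxygen (bonded to C6 and C7), held across the ring over C4, attacks C4 anti to gold (5-endo-dig closure of the ring O–C7–C6–C5–C4); the strained bicyclic oxonium then breaks its C6–O bond to a 2H-furanium/vinylgold cation that methanol captures at C4 and that is protodeaurated at C5, so the oxygen has moved from C6 to C4 and the three-membered ring has grown by C5 and C4. The closest known reaction type is the gold- or silver-catalysed ring expansion of 2-alkynyl oxiranes to furans, including its variants run in alcohols; here aromatisation is impossible because C7 is fully substituted, so the 2-methoxy-2,5-dihydrofuran should be the end point. C7 keeps the configuration set in steps 8 and 9 because its C–O bond is never broken, the new ketal centre C4 can only form with the oxygen bridge cis across the ten-membered ring (methoxy group outside), and C5=C6 is necessarily cis as part of the five-membered ring. The step needs π-activation of the alkyne to win over Lewis-acid opening of the oxirane at tertiary C7 and over attack of the ester carbonyl on C5; a soft phosphine-gold cation with a non-coordinating counter-ion, molecular sieves and few equivalents of methanol should favour the former, and the ring holds the oxirane oxygen next to C4 whereas carbonyl attack would have to build a strained meta-bridged furan.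

Step 20
Reactants: 21 bridged methyl ketal benzoate
Product: 22 bridged methyl ketal C8 alcohol
Conditions: K2CO3, MeOH, rt
Reagents that add atoms: none
Why: Base-catalysed transesterification removes the benzoate, while the C15 methyl ester only exchanges methoxide for methoxide and the ketal is base-stable.

Step 21
Reactants: 22 bridged methyl ketal C8 alcohol; 23 (E)-3-(1-methyl-1H-imidazol-4-yl)acrylic acid (N-methylurocanic acid)
Product: 25 sarcodictyin A methyl ketal, via mixed pivalic anhydride 24 (not isolated)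
Conditions: 23, t-BuCOCl, Et3N, THF, 0 °C; then 22, DMAP, 40 °C
Reagents that add atoms: none
Why: DMAP-catalysed acylation of the hindered secondary C8–OH by the mixed anhydride, attacked at its less hindered urocanoyl carbonyl, while the methyl ketal keeps C4 out of the reaction.

Step 22
Reactants: 25 sarcodictyin A methyl ketal
Product: 26 sarcodictyin A
Conditions: CSA (cat.), MeCN/H2O (2:1), rt
Reagents that add atoms: water O
Why: Mild acid-catalysed ketal hydrolysis through the bridgehead oxocarbenium ion should give the hemiketal, whose C4 configuration is dictated by the bridge; the urocanate and the methyl ester should survive.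

**Compound list**

1 | (R)-(−)-α-phellandrene, (5R)-2-methyl-5-(propan-2-yl)cyclohexa-1,3-diene | CC1=CC[C@H](C(C)C)C=C1 | starting material
2 | cis-fused 8,8-dichloro-2-methyl-5-(propan-2-yl)bicyclo[4.2.0]oct-2-en-7-one | O=C1[C@@H]2[C@@H](C(C)C)CC=C(C)[C@@H]2C1(Cl)Cl | intermediate
3 | cis-fused 2-methyl-5-(propan-2-yl)bicyclo[4.2.0]oct-2-en-7-one | O=C1[C@@H]2[C@@H](C(C)C)CC=C(C)[C@@H]2C1 | intermediate
4 | (E)-8-[(dimethylamino)methylidene]-2-methyl-5-(propan-2-yl)bicyclo[4.2.0]oct-2-en-7-one | O=C1[C@@H]2[C@@H](C(C)C)CC=C(C)[C@@H]2/C1=C\N(C)C | intermediate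
5 | methyl 2-(2,2-dimethoxyethyl)-3-methyl-6-(propan-2-yl)cyclohex-3-ene-1-carboxylate (ester acetal) | COC(=O)[C@@H]1[C@@H](C(C)C)CC=C(C)[C@@H]1CC(OC)OC | intermediate
6 | methyl 3-methyl-2-(2-oxoethyl)-6-(propan-2-yl)cyclohex-3-ene-1-carboxylate (C8 aldehyde) | COC(=O)[C@@H]1[C@@H](C(C)C)CC=C(C)[C@@H]1CC=O | intermediate
7 | (Z)-enoate diester (C8=C7 Z) | COC(=O)[C@@H]1[C@@H](C(C)C)CC=C(C)[C@@H]1C/C=C(/C)C(=O)OC | intermediate
8 | (Z)-allylic alcohol diol | OC[C@@H]1[C@@H](C(C)C)CC=C(C)[C@@H]1C/C=C(/C)CO | intermediate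
9 | (7S,8R)-7,8-epoxy diol | OC[C@@H]1[C@@H](C(C)C)CC=C(C)[C@@H]1C[C@H]2O[C@@]2(C)CO | intermediate
10 | C8 benzoate triol (7S,8S) | OC[C@@H]1[C@@H](C(C)C)CC=C(C)[C@@H]1C[C@H](OC(=O)c2ccccc2)[C@@](C)(O)CO | intermediate
11 | C6/C7 acetonide, C8 benzoate, C2 alcohol | OC[C@@H]1[C@@H](C(C)C)CC=C(C)[C@@H]1C[C@H](OC(=O)c2ccccc2)[C@]2(C)COC(C)(C)O2 | intermediate
12 | C2 aldehyde | O=C[C@@H]1[C@@H](C(C)C)CC=C(C)[C@@H]1C[C@H](OC(=O)c2ccccc2)[C@]2(C)COC(C)(C)O2 | intermediate
13 | methyl (Z)-α-bromoacrylate | COC(=O)/C(Br)=C/[C@@H]1[C@@H](C(C)C)CC=C(C)[C@@H]1C[C@H](OC(=O)c2ccccc2)[C@]2(C)COC(C)(C)O2 | intermediate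
14 | trimethylsilyl enyne ester | COC(=O)/C(C#C[Si](C)(C)C)=C/[C@@H]1[C@@H](C(C)C)CC=C(C)[C@@H]1C[C@H](OC(=O)c2ccccc2)[C@]2(C)COC(C)(C)O2 | intermediate
15 | iodoalkyne acetonide | COC(=O)/C(C#CI)=C/[C@@H]1[C@@H](C(C)C)CC=C(C)[C@@H]1C[C@H](OC(=O)c2ccccc2)[C@]2(C)COC(C)(C)O2 | intermediate
16 | iodoalkyne 6,7-diol | COC(=O)/C(C#CI)=C/[C@@H]1[C@@H](C(C)C)CC=C(C)[C@@H]1C[C@H](OC(=O)c2ccccc2)[C@@](C)(O)CO | intermediate
17 | iodoalkyne α-hydroxy aldehyde | COC(=O)/C(C#CI)=C/[C@@H]1[C@@H](C(C)C)CC=C(C)[C@@H]1C[C@H](OC(=O)c2ccccc2)[C@@](C)(O)C=O | intermediate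
18 | macrocyclic enyne 6,7-diol (C6 both epimers) | COC(=O)/C1=C/[C@@H]2[C@@H](C(C)C)CC=C(C)[C@@H]2C[C@H](OC(=O)c3ccccc3)[C@@](C)(O)C(O)C#C1 | intermediate
19 | C6 mesylate (not isolated) | COC(=O)/C1=C/[C@@H]2[C@@H](C(C)C)CC=C(C)[C@@H]2C[C@H](OC(=O)c3ccccc3)[C@@](C)(O)C(OS(C)(=O)=O)C#C1 | intermediate
20 | macrocyclic alkynyl oxirane (C6 both epimers) | COC(=O)/C1=C/[C@@H]2[C@@H](C(C)C)CC=C(C)[C@@H]2C[C@H](OC(=O)c3ccccc3)[C@@]3(C)OC3C#C1 | intermediate
21 | bridged methyl ketal with C8 benzoate | COC(=O)/C1=C/[C@@H]2[C@@H](C(C)C)CC=C(C)[C@@H]2C[C@H](OC(=O)c3ccccc3)[C@]2(C)C=C[C@@]1(OC)O2 | intermediate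
22 | bridged methyl ketal C8 alcohol | COC(=O)/C1=C/[C@@H]2[C@@H](C(C)C)CC=C(C)[C@@H]2C[C@H](O)[C@]2(C)C=C[C@@]1(OC)O2 | intermediate
23 | (E)-3-(1-methyl-1H-imidazol-4-yl)acrylic acid | OC(=O)/C=C/c1cn(C)cn1 | starting material
24 | mixed pivalic anhydride of 23 (not isolated) | CC(C)(C)C(=O)OC(=O)/C=C/c1cn(C)cn1 | intermediate
25 | sarcodictyin A methyl ketal | COC(=O)/C1=C/[C@@H]2[C@@H](C(C)C)CC=C(C)[C@@H]2C[C@H](OC(=O)/C=C/c2cn(C)cn2)[C@]2(C)C=C[C@@]1(OC)O2 | intermediate
26 | sarcodictyin A | COC(=O)/C1=C/[C@@H]2[C@@H](C(C)C)CC=C(C)[C@@H]2C[C@H](OC(=O)/C=C/c2cn(C)cn2)[C@]2(C)C=C[C@@]1(O)O2 | target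

**Step count and risks**

Total step count: 22. Longest linear sequence: 22 steps (1 to 26); acid 23 enters at step 21.

Steps most likely to fail:

Step 19 (Proposed new method). The gold catalyst may act as a Lewis acid on the oxirane instead of the alkyne, so that methanol opens the ring at tertiary C7 or a hydride shift gives a ketone; the ester carbonyl may also attack the activated alkyne. The fallback sets out from diol 18 and uses known chemistry. Gold-catalysed 5-endo-dig hydroalkoxylation of the 3-alkyne-1,2-diol by the tertiary C7–OH (Ph3PAuNTf2, CH2Cl2/MeOH) should give the bridged 3-hydroxy-2,3-dihydrofuran F1. Its allylic C6–OH is then exchanged by a Ferrier-type allylic transposition with methanol (PPTS, MeOH), which moves the double bond to C5=C6 and puts the methoxy group on C4. The fallback comes back to the route at 21.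

Step 17. Ring closure to the strained ten-membered cycloenyne may lose out to oligomerisation or to reduction of the iodoalkyne to the terminal alkyne. The fallback sets out from 13 and closes the ring at C3–C4 instead of C5–C6. Acetonide hydrolysis (AcOH/THF/H2O) gives the bromoacrylate 6,7-diol F2, and SO3·pyridine/DMSO oxidation gives the bromoacrylate hydroxy aldehyde F3. Addition of HC≡CMgBr (THF, −78 °C) gives the bromoacrylate ethynyl diol F4. An intramolecular Sonogashira coupling under high dilution (Pd(PPh3)4, CuI, Et3N, slow addition) then forms the ring and comes back to the route at 18.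

Step 12. Olefination of the hindered α-branched aldehyde may be slow, with epimerisation at C1 on heating and erosion of the alkene geometry. The fallback sets out from 12. Wittig reaction with Ph3P=CHCHO gives the (E)-enal F5, and α-iodination (I2, K2CO3, DMAP, THF/H2O) gives the (Z)-α-iodoenal F6. Oxidation with NaClO2/NaH2PO4/2-methyl-2-butene gives the (Z)-α-iodoacrylic acid F7, and Me3SiCHN2 gives the methyl (Z)-α-iodoacrylate F8. Sonogashira coupling of F8 with ethynyltrimethylsilane under the conditions of step 13 comes back to the route at 14.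

Further compounds
F1 | step 19 | bridged 3-hydroxy-2,3-dihydrofuran (C4=C5 enol ether, C6–OH, C8 benzoate) | COC(=O)/C1=C/[C@@H]2[C@@H](C(C)C)CC=C(C)[C@@H]2C[C@H](OC(=O)c3ccccc3)[C@]2(C)C(O)C=C1O2
F2 | step 17 | bromoacrylate 6,7-diol | COC(=O)/C(Br)=C/[C@@H]1[C@@H](C(C)C)CC=C(C)[C@@H]1C[C@H](OC(=O)c2ccccc2)[C@@](C)(O)CO
F3 | step 17 | bromoacrylate hydroxy aldehyde | COC(=O)/C(Br)=C/[C@@H]1[C@@H](C(C)C)CC=C(C)[C@@H]1C[C@H](OC(=O)c2ccccc2)[C@@](C)(O)C=O
F4 | step 17 | bromoacrylate ethynyl diol (C6 both epimers) | COC(=O)/C(Br)=C/[C@@H]1[C@@H](C(C)C)CC=C(C)[C@@H]1C[C@H](OC(=O)c2ccccc2)[C@@](C)(O)C(O)C#C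
F5 | step 12 | (E)-enal | O=C/C=C/[C@@H]1[C@@H](C(C)C)CC=C(C)[C@@H]1C[C@H](OC(=O)c2ccccc2)[C@]2(C)COC(C)(C)O2
F6 | step 12 | (Z)-α-iodoenal | O=C/C(I)=C/[C@@H]1[C@@H](C(C)C)CC=C(C)[C@@H]1C[C@H](OC(=O)c2ccccc2)[C@]2(C)COC(C)(C)O2
F7 | step 12 | (Z)-α-iodoacrylic acid | OC(=O)/C(I)=C/[C@@H]1[C@@H](C(C)C)CC=C(C)[C@@H]1C[C@H](OC(=O)c2ccccc2)[C@]2(C)COC(C)(C)O2
F8 | step 12 | methyl (Z)-α-iodoacrylate | COC(=O)/C(I)=C/[C@@H]1[C@@H](C(C)C)CC=C(C)[C@@H]1C[C@H](OC(=O)c2ccccc2)[C@]2(C)COC(C)(C)O2
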